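**Retrosynthetic overview**
1. The target comes from the C19 alcohol by acylation with 4-acetoxycinnamoyl chloride and then cleavage of the phenol acetate. The 13(16),14-diene comes from the C13 methyl ketone by kinetic enol triflate formation and Suzuki vinylation.
2. The C3 oxygen, a by-product of the key step, is removed by Barton–McCombie deoxygenation.
3. **Key step:** a Lewis-acid epoxide-initiated bicyclization of a cis-epoxy polyene ketone. It forms ring A (C4–C5), then ring B (C9–C10), then the C13 carbonyl oxygen traps the C8 cation from the α-face, and hydrolysis gives 8α-OH.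
4. The cis-epoxide comes from Sharpless epoxidation of a Z-allylic alcohol. That alcohol comes from a Still–Gennari Z-olefination of a nor-polyene aldehyde, which is made by terminal-selective epoxidation and periodate cleavage of commercial farnesylacetone.

**Assumptions:** (5E,9E)-farnesylacetone is commercially available. α/β follow the standard labdane drawing (C20 is β). The C14 carbinol stereocentres in compounds 6–8 are epimeric mixtures that are erased at Step 7.

---

**Step 1**
Reactants: 1 (5E,9E)-farnesylacetone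
Product: 2 (±)-13,14-epoxy-6,10,14-trimethylpentadeca-5,9-dien-2-one
Conditions: NBS, THF/H2O (3:1), 0 °C; then K2CO3, MeOH, rt
Reagents that add atoms: water (O)
Why: Bromohydrin formation (halohydrin/epoxide closure) is selective for the most accessible terminal trisubstituted alkene; the new epoxide stereocentre is racemic and is destroyed in Step 2.

**Step 2**
Reactants: 2
Product: 3 (4E,8E)-4,8-dimethyl-12-oxotrideca-4,8-dienal
Conditions: H5IO6, THF/Et2O (1:1), 0 → 25 °C
Reagents that add atoms: none
Why: Acid-mediated epoxide hydrolysis and periodate glycol cleavage remove the terminal acetone unit and leave the aldehyde, with the E,E-alkenes and ketone untouched; no new stereocentre forms.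

**Step 3**
Reactants: 3; 4 methyl 2-[bis(2,2,2-trifluoroethoxy)phosphoryl]propanoate
Product: 5 methyl (2Z,6E,10E)-2,6,10-trimethyl-14-oxopentadeca-2,6,10-trienoate
Conditions: 4, KHMDS, 18-crown-6, THF, −78 °C
Reagents that add atoms: 4, COC(=O)C(C)P(=O)(OCC(F)(F)F)OCC(F)(F)F (adds C4, C18 and C19)
Why: Still–Gennari olefination is Z-selective, so the C2 chain and the future C19 are cis, and this geometry is what later makes C19 axial.

**Step 4**
Reactants: 5
Product: 6 (2Z,6E,10E)-2,6,10-trimethylpentadeca-2,6,10-triene-1,14-diol (C14 epimers)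
Conditions: DIBAL-H (4 equiv), CH2Cl2, −78 → 0 °C; Rochelle salt work-up
Reagents that add atoms: none
Why: Excess DIBAL reduces both the enoate and the ketone, and the Z-alkene is retained; the C14 carbinol centre is epimeric and is erased in Step 7.

**Step 5**
Reactants: 6
Product: 7 (2R,3S,6E,10E)-2,3-epoxy-2,6,10-trimethylpentadeca-6,10-diene-1,14-diol (cis-epoxide; C14 epimers)
Conditions: Ti(OiPr)4, D-(−)-diethyl tartrate, TBHP, 4 Å MS, CH2Cl2, −20 °C
Reagents that add atoms: tert-butyl hydroperoxide, CC(C)(C)OO (supplies the epoxide O)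
Why: Sharpless asymmetric epoxidation reacts only the hydroxyl-directed alkene, and D-(−)-DET delivers oxygen to the face that fixes the required absolute configuration at C3 and C4; the Z-alkene gives the cis-epoxide that places C19 cis to the C2 chain.

**Step 6**
Reactants: 7
Product: 8 1-O-TBDPS derivative of 7
Conditions: TBDPSCl (1.05 equiv), imidazole, DMF, 0 → 25 °C
Reagents that add atoms: tert-butyldiphenylsilyl chloride, CC(C)(C)[Si](Cl)(c1ccccc1)c1ccccc1
Why: Silylation (protecting group) is selective for the primary alcohol over the secondary one; the silyl ether blocks the C19 oxygen from attacking the C10 cation in Step 8.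

**Step 7**
Reactants: 8
Product: 9 (2R,3S,6E,10E)-1-(TBDPSO)-2,3-epoxy-2,6,10-trimethylpentadeca-6,10-dien-14-one
Conditions: Dess–Martin periodinane, NaHCO3, CH2Cl2, 25 °C
Reagents that add atoms: none
Why: Dess–Martin oxidation converts the secondary alcohol to the methyl ketone needed as the C8-cation terminator and removes the C14 epimer mixture; the epoxide and silyl ether are untouched.

**Step 8**
Reactants: 9
Product: 10 19-(TBDPSO)-3β,8α-dihydroxy-14,15-dinorlabdan-13-one
Conditions: MeAlCl2 (3 equiv), CH2Cl2, −78 °C, 2 h; then aq. NaHCO3, warm to 25 °C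
Reagents that add atoms: water (O, on hydrolysis of the cyclic oxocarbenium/hemiketal)
Why: Proposed new method: a Lewis acid opens the cis-epoxide at tertiary C4 with inversion, and the all-E alkenes cyclize through chair–chair transition states to give trans-decalin stereocentres at C5, C10 and C9. The cis disposition of C19 and the C2 chain forces C19 axial (4β) with 3-O equatorial (3β), the absolute sense follows from the epoxide, and the C8 cation is trapped by the C13 carbonyl oxygen from the α-face, which hydrolysis converts to 8α-OH and the C13 ketone; the closest known reaction is the van Tamelen/Corey epoxy-polyene cation–olefin cyclization with carbonyl (Prins-type) termination, here with an untested 4-silyloxymethyl substituent.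

**Step 9**
Reactants: 10
Product: 11 3β-O-(phenoxythiocarbonyl) derivative of 10
Conditions: PhOC(S)Cl, DMAP, pyridine/CH2Cl2, 0 → 25 °C
Reagents that add atoms: phenyl chlorothionoformate, S=C(Cl)Oc1ccccc1
Why: Only the secondary 3β-OH is acylated, because the tertiary 8α-OH is too hindered, which prepares the Barton–McCombie substrate.

**Step 10**
Reactants: 11
Product: 12 19-(TBDPSO)-8α-hydroxy-14,15-dinorlabdan-13-one
Conditions: Bu3SnH, AIBN, toluene, 110 °C
Reagents that add atoms: none
Why: Barton–McCombie radical deoxygenation removes the C3 oxygen (C3 is not a stereocentre in the product), and C4, C5, C8, C9 and C10 are unaffected.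

**Step 11**
Reactants: 12
Product: 13 19-(TBDPSO)-8α-hydroxy-13-(trifluoromethylsulfonyloxy)-14,15-dinorlabd-13(16)-ene
Conditions: KHMDS (1.1 equiv), THF, −78 °C; then PhNTf2, −78 → 0 °C
Reagents that add atoms: N-phenyl-bis(trifluoromethanesulfonimide), O=S(=O)(C(F)(F)F)N(c1ccccc1)S(=O)(=O)C(F)(F)F
Why: Kinetic deprotonation of the methyl ketone at the less hindered C16 methyl gives the terminal enol triflate, and the tertiary alcohol is less acidic than the ketone so it stays protonated.

**Step 12**
Reactants: 13; 14 potassium vinyltrifluoroborate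
Product: 15 19-(TBDPSO)-labda-13(16),14-dien-8α-ol
Conditions: 14, PdCl2(dppf), Cs2CO3, THF/H2O (9:1), 80 °C
Reagents that add atoms: 14, C=C[B-](F)(F)F.[K+] (adds C14 and C15)
Why: Suzuki–Miyaura coupling of the vinyl triflate with a vinyl boron reagent installs the 2-substituted 1,3-diene with the alkene position fixed by the enol triflate; no stereocentre is touched.

**Step 13**
Reactants: 15
Product: 16 8α-hydroxylabda-13(16),14-dien-19-ol
Conditions: TBAF, THF, 50 °C
Reagents that add atoms: none
Why: Fluoride cleaves the Si–O bond of the hindered axial CH2OSi group, and the diene and the tertiary alcohol are stable.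

**Step 14**
Reactants: 16; 17 (E)-4-acetoxycinnamoyl chloride (made from commercial 4-acetoxycinnamic acid with (COCl)2, cat. DMF)
Product: 18 19-O-(4-acetoxy-(E)-cinnamoyl) ester of 16
Conditions: 17 (1.5 equiv), pyridine, DMAP (cat.), CH2Cl2, 0 → 25 °C
Reagents that add atoms: 17, CC(=O)Oc1ccc(/C=C/C(=O)Cl)cc1
Why: Acylation (Steglich/Schotten–Baumann-type) of the primary axial alcohol is chemoselective because the tertiary 8α-OH is too hindered; the acetate protects the phenol and the E-alkene is retained.

**Step 15**
Reactants: 18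
Product: 19 8α-hydroxylabda-13(16),14-dien-19-yl (E)-p-hydroxycinnamate (target)
Conditions: K2CO3 (0.3 equiv), MeOH/THF, 0 °C, 20 min; aq. NH4Cl
Reagents that add atoms: none
Why: The aryl acetate is far more labile to methanolysis than the hindered neopentyl cinnamate, and the phenolate formed further deactivates the cinnamate.

---

**Compound list**

| No. | Name | SMILES | Role |
|---|---|---|---|
| 1 | (5E,9E)-farnesylacetone | CC(=O)CC/C=C(\C)CC/C=C(\C)CCC=C(C)C | starting material |
| 2 | (±)-13,14-epoxy-6,10,14-trimethylpentadeca-5,9-dien-2-one | CC(=O)CC/C=C(\C)CC/C=C(\C)CCC1OC1(C)C | intermediate |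
| 3 | (4E,8E)-4,8-dimethyl-12-oxotrideca-4,8-dienal | CC(=O)CC/C=C(\C)CC/C=C(\C)CCC=O | intermediate |
| 4 | methyl 2-[bis(2,2,2-trifluoroethoxy)phosphoryl]propanoate | COC(=O)C(C)P(=O)(OCC(F)(F)F)OCC(F)(F)F | starting material |
| 5 | methyl (2Z,6E,10E)-2,6,10-trimethyl-14-oxopentadeca-2,6,10-trienoate | CC(=O)CC/C=C(\C)CC/C=C(\C)CC/C=C(/C)C(=O)OC | intermediate |
| 6 | (2Z,6E,10E)-2,6,10-trimethylpentadeca-2,6,10-triene-1,14-diol (C14 epimers) | CC(O)CC/C=C(\C)CC/C=C(\C)CC/C=C(/C)CO | intermediate |
| 7 | (2R,3S,6E,10E)-2,3-epoxy-2,6,10-trimethylpentadeca-6,10-diene-1,14-diol | CC(O)CC/C=C(\C)CC/C=C(\C)CC[C@@H]1O[C@]1(C)CO | intermediate |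
| 8 | 1-O-TBDPS ether of 7 | CC(O)CC/C=C(\C)CC/C=C(\C)CC[C@@H]1O[C@]1(C)CO[Si](c2ccccc2)(c3ccccc3)C(C)(C)C | intermediate |
| 9 | 1-(TBDPSO)-2,3-epoxy-2,6,10-trimethylpentadeca-6,10-dien-14-one (2R,3S) | CC(=O)CC/C=C(\C)CC/C=C(\C)CC[C@@H]1O[C@]1(C)CO[Si](c2ccccc2)(c3ccccc3)C(C)(C)C | intermediate |
| 10 | 19-(TBDPSO)-3β,8α-dihydroxy-14,15-dinorlabdan-13-one | CC(=O)CC[C@@H]1[C@@]2(C)CC[C@H](O)[C@](C)(CO[Si](c3ccccc3)(c4ccccc4)C(C)(C)C)[C@@H]2CC[C@@]1(C)O | intermediate |
| 11 | 3β-O-phenoxythiocarbonyl derivative of 10 | CC(=O)CC[C@@H]1[C@@]2(C)CC[C@H](OC(=S)Oc3ccccc3)[C@](C)(CO[Si](c4ccccc4)(c5ccccc5)C(C)(C)C)[C@@H]2CC[C@@]1(C)O | intermediate |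
| 12 | 19-(TBDPSO)-8α-hydroxy-14,15-dinorlabdan-13-one | CC(=O)CC[C@@H]1[C@@]2(C)CCC[C@](C)(CO[Si](c3ccccc3)(c4ccccc4)C(C)(C)C)[C@@H]2CC[C@@]1(C)O | intermediate |
| 13 | 19-(TBDPSO)-8α-hydroxy-14,15-dinorlabd-13(16)-en-13-yl triflate | C=C(OS(=O)(=O)C(F)(F)F)CC[C@@H]1[C@@]2(C)CCC[C@](C)(CO[Si](c3ccccc3)(c4ccccc4)C(C)(C)C)[C@@H]2CC[C@@]1(C)O | intermediate |
| 14 | potassium vinyltrifluoroborate | C=C[B-](F)(F)F.[K+] | starting material |
| 15 | 19-(TBDPSO)-labda-13(16),14-dien-8α-ol | C=CC(=C)CC[C@@H]1[C@@]2(C)CCC[C@](C)(CO[Si](c3ccccc3)(c4ccccc4)C(C)(C)C)[C@@H]2CC[C@@]1(C)O | intermediate |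
| 16 | 8α-hydroxylabda-13(16),14-dien-19-ol | C=CC(=C)CC[C@@H]1[C@@]2(C)CCC[C@](C)(CO)[C@@H]2CC[C@@]1(C)O | intermediate |
| 17 | (E)-4-acetoxycinnamoyl chloride | CC(=O)Oc1ccc(/C=C/C(=O)Cl)cc1 | starting material (from commercial acid) |
| 18 | 19-O-(4-acetoxy-(E)-cinnamoyl) ester of 16 | C=CC(=C)CC[C@@H]1[C@@]2(C)CCC[C@](C)(COC(=O)/C=C/c3ccc(OC(C)=O)cc3)[C@@H]2CC[C@@]1(C)O | intermediate |
| 19 | 8α-hydroxylabda-13(16),14-dien-19-yl p-hydroxycinnamate | C=CC(=C)CC[C@@H]1[C@@]2(C)CCC[C@](C)(COC(=O)/C=C/c3ccc(O)cc3)[C@@H]2CC[C@@]1(C)O | target |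

---

**Total step count:** 15 steps.
**Longest linear sequence:** 15 steps, from compound 1 to 19; the preparation of 17 runs in parallel.

**Three steps most likely to fail**
1. **Step 8 (bicyclization).** The electron-withdrawing CH2OSi group on the epoxide carbon can divert opening to C3, and the Meinwald rearrangement or C19-oxygen capture at C10 can compete.
   Fallback: change to a radical cascade, treating epoxide 9 with Cp2TiCl (catalytic, Mn, collidine·HCl, TMSCl) to give the Δ8(17)-bicycle with 3β-OH, separating the C4 epimers, and setting 8α-OH by Mukaiyama hydration.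
2. **Step 5 (Sharpless epoxidation of the Z-trisubstituted allylic alcohol).** Rate and ee are lower for Z-alkenols.
   Fallback: make racemic cis-epoxy alcohol with VO(acac)2/TBHP and resolve it by lipase-catalysed acylation (kinetic resolution) instead of using an asymmetric catalyst.
3. **Step 11 (regioselective kinetic enol triflation in the presence of free 8α-OH).** Scrambling to the C12 enolate would give the wrong diene.
   Fallback: add vinylMgBr to ketone 12 to give the sclareol-type 13-hydroxy-14-ene, then protect 8-OH as its TES ether and dehydrate the allylic tertiary alcohol with Burgess reagent.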